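**Retrosynthetic overview**
- The strategy rests on the seven-membered ring C1–C5–C6–C7–C8=C9–C10 of the trans-fused hydroazulene, read as a latent cyclohepta-1,4-diene. C8=C9 is already present, the cis C5–H/C6–O pair is what syn hydroboration of a C5=C6 alkene leaves, and the quaternary C1 sits at a Cope terminus.
- Key disconnection: C1–C10 and C6–C8/C7–C8, a dirhodium vinylcarbenoid [4+3] annulation (cyclopropanation, then divinylcyclopropane Cope) between a 2-vinylcyclopentene and methyl 2-diazobut-3-enoate. The ester that lands on C8 is later reduced to the C8 methyl.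
- Ring order: the five-membered ring (C1–C5, with the C2 oxygen) is bought as (S)-4-silyloxycyclopentenone and never opened. The seven-membered ring is annulated onto it in step 7, and no other ring is formed.
- Endgame on the core: C6 anisoate, C4 ketone (masked as a dioxolane until then) to the isopropyl carbinol, C2 silyl ether to the acetate.

Key step: step 7

**Remarks on the chemistry (assumptions)**
- Bicyclic compounds carry daucane numbering: C1 ring-fusion C–Me, C2 CH–O, C3 CH2, C4, C5 ring-fusion CH, C6 CH–O, C7 CH2, C8, C9, C10 CH2. β is the face of the five-membered ring that carries C10 at C1; the C1 methyl is α. The target is (1R,2S,4R,5S,6S): C2–OAc β, C4–OH α, C4–iPr β, C5–H β, C6–O β.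
- TBS = tert-butyldimethylsilyl. Rh2(S-DOSP)4 = dirhodium tetrakis[(S)-N-(4-dodecylbenzenesulfonyl)prolinate].
- The S catalyst is chosen on the assumption that vinyldiazoacetates follow the usual sense of induction of this catalyst family with monosubstituted alkenes. If the sense proves opposite, the R antipode is used in the same way.

**Route**

Step 1
Reactants: 1 (S)-4-(tert-butyldimethylsilyloxy)cyclopent-2-en-1-one
Product: 2 (3S,4S)-4-(tert-butyldimethylsilyloxy)-3-methyl-1-(trimethylsilyloxy)cyclopent-1-ene (methyl trans to OTBS)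
Conditions: Me2CuLi (from MeLi and CuI), TMSCl, THF, −78 °C; Et3N, pentane, aq NaHCO3 work-up
Reagents that add atoms: lithium dimethylcuprate [Li+].C[Cu-]C; chlorotrimethylsilane C[Si](C)(C)Cl
Why: Gilman cuprate 1,4-addition accelerated by TMSCl puts the methyl on the β-carbon (future C1) anti to the silyloxy group and traps the enolate as its silyl enol ether before siloxide can be expelled; the new methine stereocentre is transient.

Step 2
Reactants: 2 (3S,4S)-4-(tert-butyldimethylsilyloxy)-3-methyl-1-(trimethylsilyloxy)cyclopent-1-ene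
Product: 3 (S)-4-(tert-butyldimethylsilyloxy)-3-methylcyclopent-2-en-1-one
Conditions: Pd(OAc)2 (10 mol %), O2 (1 atm), DMSO, 25 °C
Reagents that add atoms: none
Why: Saegusa–Ito dehydrosilylation (divalent palladium, reoxidised by O2) restores the enone under neutral conditions, erasing the transient stereocentre and leaving the carbinol centre untouched.

Step 3
Reactants: 3 (S)-4-(tert-butyldimethylsilyloxy)-3-methylcyclopent-2-en-1-one
Product: 4 (S)-4-(tert-butyldimethylsilyloxy)-2-iodo-3-methylcyclopent-2-en-1-one
Conditions: I2, pyridine, CH2Cl2, 0 → 25 °C, dark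
Reagents that add atoms: iodine II
Why: Johnson α-iodination, in which pyridine adds conjugately, the enolate is iodinated and pyridinium iodide is lost (Baylis–Hillman-type addition–elimination), gives the α-iodoenone without strong base.

Step 4
Reactants: 4 (S)-4-(tert-butyldimethylsilyloxy)-2-iodo-3-methylcyclopent-2-en-1-one
Product: 5 (S)-8-(tert-butyldimethylsilyloxy)-6-iodo-7-methyl-1,4-dioxaspiro[4.4]non-6-ene
Conditions: (TMSOCH2)2, TMSOTf (5 mol %), CH2Cl2, −78 → −20 °C; pyridine quench
Reagents that add atoms: 1,2-bis(trimethylsilyloxy)ethane C[Si](C)(C)OCCO[Si](C)(C)C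
Why: Noyori ketalisation converts the electrophilic α-iodoenone carbonyl into the dioxolane at low temperature with hexamethyldisiloxane as the only by-product, and no base is present that could eliminate the allylic silyl ether.

Step 5
Reactants: 5 (S)-8-(tert-butyldimethylsilyloxy)-6-iodo-7-methyl-1,4-dioxaspiro[4.4]non-6-ene; 6 vinylboronic acid pinacol ester
Product: 7 (S)-8-(tert-butyldimethylsilyloxy)-7-methyl-6-vinyl-1,4-dioxaspiro[4.4]non-6-ene
Conditions: PdCl2(dppf) (5 mol %), K3PO4, 1,4-dioxane/H2O, 70 °C; diene used promptly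
Reagents that add atoms: none
Why: Suzuki–Miyaura coupling of the hindered tetrasubstituted vinyl iodide with the small vinylboronate (oxidative addition to zerovalent palladium, base-assisted transmetalation, reductive elimination) gives the 2-vinylcyclopentene diene, and the ketal and silyl ether tolerate aqueous phosphate.

Step 6
Reactants: 8 methyl but-3-enoate
Product: 9 methyl 2-diazobut-3-enoate
Conditions: 4-acetamidobenzenesulfonyl azide, DBU, MeCN, 0 °C; extracted into pentane, kept cold, used at once
Reagents that add atoms: 4-acetamidobenzenesulfonyl azide CC(=O)Nc1ccc(cc1)S(=O)(=O)N=[N+]=[N-]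
Why: Regitz diazo transfer to the DBU-generated dienolate at the α-carbon gives the vinyldiazoacetate, which is handled cold and fresh because it electrocyclises to a pyrazole on standing.

Step 7
Reactants: 7 (S)-8-(tert-butyldimethylsilyloxy)-7-methyl-6-vinyl-1,4-dioxaspiro[4.4]non-6-ene; 9 methyl 2-diazobut-3-enoate
Product: 11 methyl (1R,2S)-2-(tert-butyldimethylsilyloxy)-4,4-(ethylenedioxy)-1-methylhydroazulene-5,8-diene-8-carboxylate (daucane numbering; C5=C6 and C8=C9), via cis-divinylcyclopropane 10 (not isolated)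
Conditions: Rh2(S-DOSP)4 (1 mol %), slow addition of 9 (pentane solution), hexanes, −78 → 25 °C; then toluene, 80–110 °C until 10 is consumed
Reagents that add atoms: none
Why: Rh2(S-DOSP)4 decomposes 9 with loss of N2 to a donor/acceptor dirhodium vinylcarbenoid whose carbon C8 adds across the terminal vinyl C6=C7 of 7 (bonds C8–C7 and C8–C6) with the carbenoid vinyl cis to the cyclopentenyl group, and the resulting cis-divinylcyclopropane 10 then undergoes a boat [3,3] shift that forms C10–C1 and breaks C6–C8. The closest known reaction type is the dirhodium-catalysed tandem cyclopropanation/Cope rearrangement of vinyldiazoacetates with dienes (formal [4+3] cycloaddition), including Z-substituted termini that give quaternary carbons on warming. The seven-membered ring (C1, C5–C10) is closed by this sigmatropic ring expansion of the cyclopropane onto the existing cyclopentene, which leaves C5=C6 and C8=C9 (ester on C8) as the 1,4-diene. The one new stereocentre that survives, quaternary C1, is fixed by the catalyst-set configuration of C6 in 10 and relayed stereospecifically through the boat transition state, in which the C1 methyl is the inward (Z) substituent and C10 bonds to the face of C1 cis to the C2 silyloxy group. The step needs site selectivity (the monosubstituted vinyl reacts, the tetrasubstituted C1=C5 is too hindered to be cyclopropanated, and insertion into the allylic C2–H is slower than cyclopropanation of a terminal alkene), cis diastereoselectivity, which is inherent to donor/acceptor carbenoids, and enantioface selection at C6=C7, which the chiral catalyst imposes because the C2 stereocentre is remote. Heating is expected to be needed because of the inward methyl and the silyloxy group that flanks the forming bond.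

Step 8
Reactants: 11 methyl (1R,2S)-2-(tert-butyldimethylsilyloxy)-4,4-(ethylenedioxy)-1-methylhydroazulene-5,8-diene-8-carboxylate
Product: 13 methyl (1R,2S,5S,6S)-2-(tert-butyldimethylsilyloxy)-4,4-(ethylenedioxy)-6-hydroxy-1-methylhydroazulen-8-ene-8-carboxylate (trans ring fusion; C5–H and C6–OH both β), via C6 alkylborane 12 (not isolated)
Conditions: BH3·THF (1.1 equiv), THF, 0 °C; then NaBO3·4H2O, H2O, 25 °C
Reagents that add atoms: borane–tetrahydrofuran B.C1CCOC1; sodium perborate [Na+].[O-]OB=O
Why: Brown hydroboration–oxidation, in which borane adds syn across the electron-rich trisubstituted C5=C6 with boron at the less substituted C6 and on the face opposite the angular C1 methyl, sets C5–H and C6–O cis and the ring fusion trans, perborate oxidises the C–B bond with retention, and the electron-poor enoate C8=C9 reacts much more slowly with the limited borane.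

Step 9
Reactants: 13 methyl (1R,2S,5S,6S)-2-(tert-butyldimethylsilyloxy)-4,4-(ethylenedioxy)-6-hydroxy-1-methylhydroazulen-8-ene-8-carboxylate
Product: 14 (1R,2S,5S,6S)-2-(tert-butyldimethylsilyloxy)-4,4-(ethylenedioxy)-8-(hydroxymethyl)-1-methylhydroazulen-8-en-6-ol
Conditions: iBu2AlH (3.5 equiv), CH2Cl2, −78 °C; aq KNaC4H4O6 (potassium sodium tartrate) work-up
Reagents that add atoms: none
Why: DIBAL 1,2-reduction of the conjugated ester gives the primary allylic alcohol at low temperature without touching the ketal or the silyl ether.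

Step 10
Reactants: 14 (1R,2S,5S,6S)-2-(tert-butyldimethylsilyloxy)-4,4-(ethylenedioxy)-8-(hydroxymethyl)-1-methylhydroazulen-8-en-6-ol
Product: 15 (1R,2S,5S,6S)-2-(tert-butyldimethylsilyloxy)-8-(chloromethyl)-4,4-(ethylenedioxy)-1-methylhydroazulen-8-en-6-ol
Conditions: MsCl (1.2 equiv), LiCl, 2,4,6-collidine, DMF, 0 °C
Reagents that add atoms: lithium chloride [Li+].[Cl-]
Why: Collington–Meyers chlorination, in which the primary allylic alcohol is mesylated faster than the hindered secondary C6–OH and displaced in place by chloride (SN2) under collidine buffering, gives the primary allylic chloride selectively.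

Step 11
Reactants: 15 (1R,2S,5S,6S)-2-(tert-butyldimethylsilyloxy)-8-(chloromethyl)-4,4-(ethylenedioxy)-1-methylhydroazulen-8-en-6-ol
Product: 16 (1R,2S,5S,6S)-2-(tert-butyldimethylsilyloxy)-4,4-(ethylenedioxy)-1,8-dimethylhydroazulen-8-en-6-ol
Conditions: LiEt3BH (3 equiv), THF, 0 → 25 °C
Reagents that add atoms: none
Why: SN2 displacement of the primary allylic chloride by the borohydride gives the C8 methyl with the double bond kept at C8=C9, one extra equivalent being consumed by the free C6–OH.

Step 12
Reactants: 16 (1R,2S,5S,6S)-2-(tert-butyldimethylsilyloxy)-4,4-(ethylenedioxy)-1,8-dimethylhydroazulen-8-en-6-ol; 17 4-methoxybenzoyl chloride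
Product: 18 (1R,2S,5S,6S)-2-(tert-butyldimethylsilyloxy)-4,4-(ethylenedioxy)-1,8-dimethylhydroazulen-8-en-6-yl 4-methoxybenzoate
Conditions: pyridine, DMAP, CH2Cl2, 25–40 °C
Reagents that add atoms: none
Why: DMAP-catalysed O-acylation through the acylpyridinium ion esterifies the only free hydroxyl group, the secondary C6–OH.

Step 13
Reactants: 18 (1R,2S,5S,6S)-2-(tert-butyldimethylsilyloxy)-4,4-(ethylenedioxy)-1,8-dimethylhydroazulen-8-en-6-yl 4-methoxybenzoate
Product: 19 (1R,2S,5S,6S)-2-(tert-butyldimethylsilyloxy)-1,8-dimethyl-4-oxohydroazulen-8-en-6-yl 4-methoxybenzoate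
Conditions: PPTS (0.2 equiv), acetone/H2O (10:1), 45 °C
Reagents that add atoms: water O
Why: Mild acid-catalysed hydrolysis of the dioxolane leaves the silyl ether and the aroate intact and is not basic enough to eliminate the β-acyloxy group or epimerise C5.

Step 14
Reactants: 19 (1R,2S,5S,6S)-2-(tert-butyldimethylsilyloxy)-1,8-dimethyl-4-oxohydroazulen-8-en-6-yl 4-methoxybenzoate; 20 isopropylmagnesium chloride
Product: 22 (1R,2S,4R,5S,6S)-2-(tert-butyldimethylsilyloxy)-4-hydroxy-4-isopropyl-1,8-dimethylhydroazulen-8-en-6-yl 4-methoxybenzoate, via isopropylcerium dichloride 21 (not isolated)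
Conditions: 20 and anhydrous CeCl3, THF, −78 °C, 1 h; then 19, −78 °C; aq NH4Cl
Reagents that add atoms: cerium trichloride Cl[Ce](Cl)Cl
Why: Imamoto organocerium 1,2-addition uses a weakly basic, oxophilic reagent that adds to the ketone at −78 °C without enolisation, β-elimination or attack on the electron-rich aroate, and the isopropyl group should approach C4 on the β-face, anti to the axial C1 methyl and to the C5–C6 bond, so that the hydroxyl ends α (cis to the C1 methyl).

Step 15
Reactants: 22 (1R,2S,4R,5S,6S)-2-(tert-butyldimethylsilyloxy)-4-hydroxy-4-isopropyl-1,8-dimethylhydroazulen-8-en-6-yl 4-methoxybenzoate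
Product: 23 (1R,2S,4R,5S,6S)-2,4-dihydroxy-4-isopropyl-1,8-dimethylhydroazulen-8-en-6-yl 4-methoxybenzoate
Conditions: Bu4NF, AcOH (1:1), THF, 25–45 °C
Reagents that add atoms: none
Why: Fluoride desilylation buffered with acetic acid frees the secondary C2–OH without acyl migration or dehydration of the tertiary alcohol.

Step 16
Reactants: 23 (1R,2S,4R,5S,6S)-2,4-dihydroxy-4-isopropyl-1,8-dimethylhydroazulen-8-en-6-yl 4-methoxybenzoate
Product: 24 (1R,2S,4R,5S,6S)-2-acetoxy-4-hydroxy-4-isopropyl-1,8-dimethylhydroazulen-8-en-6-yl 4-methoxybenzoate (CNP0171090.1)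
Conditions: Ac2O (1.5 equiv), pyridine, DMAP (0.1 equiv), CH2Cl2, 0 → 25 °C
Reagents that add atoms: acetic anhydride CC(=O)OC(C)=O
Why: DMAP-catalysed acetylation takes the secondary C2–OH, while the hindered tertiary C4–OH does not react under these conditions.

**Compound list**
1 | (S)-4-(tert-butyldimethylsilyloxy)cyclopent-2-en-1-one | O=C1C=C[C@@H](O[Si](C)(C)C(C)(C)C)C1 | starting material
2 | (3S,4S)-4-(tert-butyldimethylsilyloxy)-3-methyl-1-(trimethylsilyloxy)cyclopent-1-ene | C[Si](C)(C)OC1=C[C@H](C)[C@@H](O[Si](C)(C)C(C)(C)C)C1 | intermediate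
3 | (S)-4-(tert-butyldimethylsilyloxy)-3-methylcyclopent-2-en-1-one | O=C1C=C(C)[C@@H](O[Si](C)(C)C(C)(C)C)C1 | intermediate
4 | (S)-4-(tert-butyldimethylsilyloxy)-2-iodo-3-methylcyclopent-2-en-1-one | O=C1C(I)=C(C)[C@@H](O[Si](C)(C)C(C)(C)C)C1 | intermediate
5 | (S)-8-(tert-butyldimethylsilyloxy)-6-iodo-7-methyl-1,4-dioxaspiro[4.4]non-6-ene | IC1=C(C)[C@@H](O[Si](C)(C)C(C)(C)C)CC12OCCO2 | intermediate
6 | vinylboronic acid pinacol ester | C=CB1OC(C)(C)C(C)(C)O1 | starting material
7 | (S)-8-(tert-butyldimethylsilyloxy)-7-methyl-6-vinyl-1,4-dioxaspiro[4.4]non-6-ene | C=CC1=C(C)[C@@H](O[Si](C)(C)C(C)(C)C)CC12OCCO2 | intermediate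
8 | methyl but-3-enoate | C=CCC(=O)OC | starting material
9 | methyl 2-diazobut-3-enoate | C=CC(=[N+]=[N-])C(=O)OC | intermediate
10 | methyl (1S,2S)-2-[(8S)-8-(tert-butyldimethylsilyloxy)-7-methyl-1,4-dioxaspiro[4.4]non-6-en-6-yl]-1-vinylcyclopropane-1-carboxylate (alkenyl groups cis) | COC(=O)[C@]1(C=C)C[C@H]1C2=C(C)[C@@H](O[Si](C)(C)C(C)(C)C)CC23OCCO3 | intermediate
11 | methyl (1R,2S)-2-(tert-butyldimethylsilyloxy)-4,4-(ethylenedioxy)-1-methylhydroazulene-5,8-diene-8-carboxylate | COC(=O)C1=CC[C@@]2(C)[C@@H](O[Si](C)(C)C(C)(C)C)CC3(OCCO3)C2=CC1 | intermediate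
12 | C6 alkylborane of 11 (BH2 at C6 β, H at C5 β) | B[C@H]1CC(C(=O)OC)=CC[C@@]2(C)[C@@H](O[Si](C)(C)C(C)(C)C)CC3(OCCO3)[C@H]12 | intermediate
13 | methyl (1R,2S,5S,6S)-2-(tert-butyldimethylsilyloxy)-4,4-(ethylenedioxy)-6-hydroxy-1-methylhydroazulen-8-ene-8-carboxylate | O[C@H]1CC(C(=O)OC)=CC[C@@]2(C)[C@@H](O[Si](C)(C)C(C)(C)C)CC3(OCCO3)[C@H]12 | intermediate
14 | (1R,2S,5S,6S)-2-(tert-butyldimethylsilyloxy)-4,4-(ethylenedioxy)-8-(hydroxymethyl)-1-methylhydroazulen-8-en-6-ol | O[C@H]1CC(CO)=CC[C@@]2(C)[C@@H](O[Si](C)(C)C(C)(C)C)CC3(OCCO3)[C@H]12 | intermediate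
15 | (1R,2S,5S,6S)-2-(tert-butyldimethylsilyloxy)-8-(chloromethyl)-4,4-(ethylenedioxy)-1-methylhydroazulen-8-en-6-ol | O[C@H]1CC(CCl)=CC[C@@]2(C)[C@@H](O[Si](C)(C)C(C)(C)C)CC3(OCCO3)[C@H]12 | intermediate
16 | (1R,2S,5S,6S)-2-(tert-butyldimethylsilyloxy)-4,4-(ethylenedioxy)-1,8-dimethylhydroazulen-8-en-6-ol | O[C@H]1CC(C)=CC[C@@]2(C)[C@@H](O[Si](C)(C)C(C)(C)C)CC3(OCCO3)[C@H]12 | intermediate
17 | 4-methoxybenzoyl chloride | COc1ccc(C(Cl)=O)cc1 | starting material
18 | (1R,2S,5S,6S)-2-(tert-butyldimethylsilyloxy)-4,4-(ethylenedioxy)-1,8-dimethylhydroazulen-8-en-6-yl 4-methoxybenzoate | COc1ccc(C(=O)O[C@H]2CC(C)=CC[C@@]3(C)[C@@H](O[Si](C)(C)C(C)(C)C)CC4(OCCO4)[C@H]23)cc1 | intermediate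
19 | (1R,2S,5S,6S)-2-(tert-butyldimethylsilyloxy)-1,8-dimethyl-4-oxohydroazulen-8-en-6-yl 4-methoxybenzoate | COc1ccc(C(=O)O[C@H]2CC(C)=CC[C@@]3(C)[C@@H](O[Si](C)(C)C(C)(C)C)CC(=O)[C@H]23)cc1 | intermediate
20 | isopropylmagnesium chloride | CC(C)[Mg]Cl | starting material
21 | isopropylcerium dichloride | CC(C)[Ce](Cl)Cl | intermediate
22 | (1R,2S,4R,5S,6S)-2-(tert-butyldimethylsilyloxy)-4-hydroxy-4-isopropyl-1,8-dimethylhydroazulen-8-en-6-yl 4-methoxybenzoate | COc1ccc(C(=O)O[C@H]2CC(C)=CC[C@@]3(C)[C@@H](O[Si](C)(C)C(C)(C)C)C[C@@](O)(C(C)C)[C@H]23)cc1 | intermediate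
23 | (1R,2S,4R,5S,6S)-2,4-dihydroxy-4-isopropyl-1,8-dimethylhydroazulen-8-en-6-yl 4-methoxybenzoate | COc1ccc(C(=O)O[C@H]2CC(C)=CC[C@@]3(C)[C@@H](O)C[C@@](O)(C(C)C)[C@H]23)cc1 | intermediate
24 | (1R,2S,4R,5S,6S)-2-acetoxy-4-hydroxy-4-isopropyl-1,8-dimethylhydroazulen-8-en-6-yl 4-methoxybenzoate (CNP0171090.1) | COc1ccc(C(=O)O[C@H]2CC(C)=CC[C@@]3(C)[C@@H](OC(C)=O)C[C@@](O)(C(C)C)[C@H]23)cc1 | target

**Step count**
Total: 16 steps. Longest linear sequence: 15 steps (1 to 24 through steps 1–5 and 7–16); step 6 is a one-step side branch.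

**Steps most likely to fail and fallbacks**

Step 7. The carbenoid may insert into the allylic, oxygen-activated C2–H bond of 7, or the catalyst may control the face of the twisted vinyl group only weakly, so that the wrong C1 epimer of 11 grows. The Cope step may also stall, because the methyl points inward and C10 must bond beside the silyloxy group. The fallback takes the carbenoid step off the sensitive diene. Vinylboronate 6 is cyclopropanated with 9 under Rh2(S-DOSP)4 in hexanes to give methyl (1R,2R)-2-(4,4,5,5-tetramethyl-1,3,2-dioxaborolan-2-yl)-1-vinylcyclopropane-1-carboxylate F1 (vinyl and boryl cis), which is purified as a stable single isomer. F1 is then joined to iodide 5 by Suzuki–Miyaura coupling (Pd(OAc)2, SPhos, K3PO4, toluene/H2O, 80 °C), which proceeds with retention at the cyclopropyl carbon. This fallback sets out from 6 and 9, brings in 5, and returns to the route at 10, which rearranges to 11 on continued heating.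

Step 8. Borane may reduce the conjugated ester in competition with the hindered ring-fusion alkene, or add with eroded regio- or facial control. The fallback replaces hydroboration by epoxidation and radical opening. Compound 11 is epoxidised with mCPBA/NaHCO3 in CH2Cl2; the enoate is inert to peracid and attack is again expected anti to the C1 methyl. This gives methyl (1S,2S)-2-(tert-butyldimethylsilyloxy)-5,6-epoxy-4,4-(ethylenedioxy)-1-methylhydroazulen-8-ene-8-carboxylate F2 (epoxide on the β-face). F2 is opened with Cp2TiCl (trivalent titanium, made from Cp2TiCl2 and Mn powder) in THF with water as hydrogen-atom source. Homolysis gives the tertiary C5 radical and a C6–O–Ti bond, and hydrogen-atom transfer to C5 on the face away from the angular methyl gives the anti-Markovnikov alcohol. This fallback sets out from 11 and returns at 13.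

Step 14. The β-acyloxy ketone 19 may enolise and lose anisic acid, epimerise at C5, or be attacked at the ester, and it is already exposed to these risks in the hydrolysis of step 13. The fallback reverses the order so that no β-acyloxy ketone is ever made. From 16 the dioxolane is hydrolysed first (PPTS, wet acetone) to (1R,2S,5S,6S)-2-(tert-butyldimethylsilyloxy)-6-hydroxy-1,8-dimethylhydroazulen-8-en-4-one F3. Excess isopropylcerium reagent (iPrMgCl, CeCl3, THF, −78 °C) is then added; the first equivalent forms the C6 alkoxide, which cannot leave. This gives (1R,2S,4R,5S,6S)-2-(tert-butyldimethylsilyloxy)-4-isopropyl-1,8-dimethylhydroazulen-8-ene-4,6-diol F4. The secondary C6–OH of F4 is acylated selectively with 17 (pyridine, DMAP), the tertiary C4–OH being inert. This fallback sets out from 16 and returns at 22.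

**Further compounds**
F1 | step 7 | methyl (1R,2R)-2-(4,4,5,5-tetramethyl-1,3,2-dioxaborolan-2-yl)-1-vinylcyclopropane-1-carboxylate | COC(=O)[C@]1(C=C)C[C@H]1B2OC(C)(C)C(C)(C)O2
F2 | step 8 | methyl (1S,2S)-2-(tert-butyldimethylsilyloxy)-5,6-epoxy-4,4-(ethylenedioxy)-1-methylhydroazulen-8-ene-8-carboxylate (β-epoxide) | COC(=O)C1=CC[C@@]2(C)[C@@H](O[Si](C)(C)C(C)(C)C)CC3(OCCO3)[C@@]24O[C@H]4C1
F3 | step 14 | (1R,2S,5S,6S)-2-(tert-butyldimethylsilyloxy)-6-hydroxy-1,8-dimethylhydroazulen-8-en-4-one | O[C@H]1CC(C)=CC[C@@]2(C)[C@@H](O[Si](C)(C)C(C)(C)C)CC(=O)[C@H]12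
F4 | step 14 | (1R,2S,4R,5S,6S)-2-(tert-butyldimethylsilyloxy)-4-isopropyl-1,8-dimethylhydroazulen-8-ene-4,6-diol | O[C@H]1CC(C)=CC[C@@]2(C)[C@@H](O[Si](C)(C)C(C)(C)C)C[C@@](O)(C(C)C)[C@H]12
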